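# Proposed total synthesis of CNP0254933.0 (16) by aldol aromatisation of a diprenylated diketo-dioxinone

Ring A locants C1–C6 follow the benzoic acid numbering of the target 16 (C1 carboxyl-bearing, C2 OMe, C3 prenyl, C4 OH, C5 prenyl, C6 arylethyl). The same locants are used for the corresponding carbons of every precursor; C7 and C8 are the bridge carbons to ring B.

## The problem

The target 16 is a bibenzyl: ring B is a para-substituted phenol, joined by a CH2CH2 bridge to ring A, a benzoic acid in which all six carbons carry a substituent. There is no stereocentre, so the difficulty is entirely regiochemical. Six different positions must be addressed on one ring, and substitution on a preformed resorcylate would face O- versus C-prenylation and linear versus branched prenyl transfer. The two ring A oxygens must be differentiated against their innate reactivity: in a 2,4-dihydroxybenzoate the non-chelated C4 hydroxyl is alkylated first, whereas here the chelated C2 oxygen carries the methyl group and C4 stays free. The fragile groups are the two trisubstituted olefins ortho to a free phenol, which acid closes to chromans and which exclude hydrogenation and electrophilic oxidants. The electron-rich, doubly ortho-substituted benzoic acid is also delicate: it decarboxylates in hot acid and its simple esters resist saponification. The enabling feature is the polyketide pattern of ring A: with the carboxyl on C1 and oxygens on C2 and C4, carbons C1 to C6 are carbons 2 to 7 of a 3,5,7-trioxo acid, which folds to the arene by a C1-to-C6 aldol condensation. If the carboxyl and the C2 oxygen are tied together as an acetonide (a 1,3-dioxin-4-one), that folding is the only six-membered closure open to the chain and the two oxygens emerge already distinguished.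

## Retrosynthesis

**16 from 15.** The last disconnection cuts three oxygen–allyl bonds: the ester at the C1 carboxyl and the aryl ethers at C4 and on ring B. Benzyl groups would need hydrogenolysis, which the prenyl olefins cannot survive. Acid-labile groups would need acid beside ortho-prenyl phenols. A methyl ester flanked by the C2 and C6 substituents could not be saponified. Compound 15 is no simpler in skeleton, but it has no acidic proton and carries only groups that zerovalent palladium removes in one neutral operation. The forward reaction must also ionise the hindered C4 ether and leave the prenyl chains alone.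

**15 from 14, 13 and 12.** Cutting the C2 oxygen–methyl bond gives salicylate 14. Rejoining its C2 oxygen and carboxyl through an isopropylidene acetal gives benzodioxinone 13, and cutting the C4 oxygen–allyl bond gives 12. The order is what matters. In 12 the C2 oxygen is inside the acetal and C4–OH is the only phenol, so C4 is capped first; opening the acetal then exposes C2–OH alone for methylation. Selective methylation of a free 2,4-dihydroxybenzoate would place the methyl group on C4 instead. The forward steps need an alkoxide to reach a lactone carbonyl flanked by the C6 chain, and a chelated, hindered phenol to be methylated.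

**12 from 10 (through 11).** The ring is opened at the C1–C6 bond and the aromatisation is undone. This cut is preferred over cuts at C2–C3 or C4–C5 because it leaves each ring carbon attached to its own substituent in the open chain, so ring A regiochemistry reduces to chain connectivity. It is also the bond a tetraketide forms in nature. Precursor 10 is acyclic apart from the dioxinone. The forward reaction must direct the dioxinone alpha carbon C1 onto the C6 ketone and nowhere else.

**10 from 9 and 3.** The chain is cut at C5–C6. The neighbouring C3–C4 cut was weighed and set aside for four reasons: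
- the C6 carbonyl would have to travel as a ketal inside a branched acyl donor;
- two branched carbons would have to be joined next to a quaternary centre;
- the amide enolate would be open to beta-elimination of the ketal oxygen;
- the ketal would have to be removed with acid beside two prenyl groups.

The C5–C6 cut brings the C6 carbonyl in last, from an unbranched amide, and leaves nothing to unmask. Compound 9 is a keto-dioxinone with both prenyl groups in place, and 3 is a simple Weinreb amide. The forward reaction needs a dianion of 9 that is acylated at its terminal carbon C5.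

**9 from 6 and 8; 6 from 4 and 5; 8 from 7.** Cutting C3–C4 gives the gamma-prenylated dioxinone 6 and acid chloride 8. Cutting the bond from C3 to its prenyl CH2 gives dioxinone 4 and prenyl bromide 5. Each prenyl group therefore arrives on a defined carbon: the C3 prenyl by alkylation, the C5 prenyl as the tail of acid 7. No prenylation has to choose among C3, C5 and oxygen of a polyketone. The forward reactions need gamma-selective alkylation and acylation of dioxinone dienolates.

**3 from 2 and 1.** Cutting the amide C–N bond and the two oxygen–allyl bonds leads back to phloretic acid 1. The allyl ether on ring B is chosen to match the final global deprotection.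

## Roads not taken

**Alternative 1:** The cut is made at the two CH2–CH= bonds of the prenyl groups. In the forward direction the 3,5-bis(chloromethyl) arene A2 would be coupled twice with vinyl bromide A3 by nickel-catalysed cathodic reduction with zinc as sacrificial anode, giving A1.
- Merits: the prenyl groups are made late by sp3–sp2 coupling, so there is no linear/branched or O/C ambiguity. No polyketone is handled, and no strong base or cryogenic step is needed. In these respects it is better than the chosen plan.
- Weak points: A2 is itself a hexasubstituted arene whose assembly, including the 2-OMe/4-O differentiation, is left unsolved and would take many steps. Its benzylic chlorides sit ortho to a carbonate-protected phenol and can collapse to quinone methides. Both couplings must succeed on one molecule, against reduction and benzyl homocoupling. A1 then needs three different deprotections, one of them saponification of a methyl benzoate with two ortho substituents.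
- Comparison: the chosen plan builds ring A with all six substituents and differentiated oxygens in one step, and ends with a single neutral deprotection. It pays with enolate chemistry at low temperature.

**Alternative 2:** The cut is made through ring A at C2–C3 and C4–C5. Cyclobutenone A5 would be heated with siloxyalkyne A6 in a Danheiser benzannulation: 4-electron opening to a vinylketene, cycloaddition, a second 4-electron opening and 6-electron closure, giving phenol A4.
- Merits: the reaction is convergent, neutral and thermal, with regiochemistry fixed by the pericyclic cascade. The two ring A oxygens come out differentiated (free OH at the future C2, silyl ether at C4), which equals the chosen plan on its central point.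
- Weak points: A4 lacks the carboxyl carbon; C1 is a C–H between the hydroxyl and the arylethyl chain and would have to be carboxylated late on a pentasubstituted, prenyl-bearing phenol. Both partners are multistep targets, and A5 in particular needs a regiodefined 2,3-dialkylcyclobutenone.
- Comparison: the chosen plan has the carboxyl carbon in the chain from the start and uses simpler building blocks. The benzannulation avoids the sensitive triketide and would be attractive if a late carboxylation were acceptable.

**Alternative 3:** The cut is made at C5–C6 and C2–C3. The lithium enolate of the symmetric ketone A8 would displace chloride from the chloroalkylidene malonate A9; a second deprotonation would then close the ring through the other alpha carbon onto one ester, giving resorcylate A7.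
- Merits: the symmetric ketone removes all enolate regiochemistry and carries both prenyl groups in one building block. The ring is made in one pot, and A7 would be one selective allylation away from 14. In step count this road is likely shorter than the chosen one.
- Weak points: vinylic substitution on a tetrasubstituted chloroalkene by a ketone enolate, followed by ring closure through the second and more hindered alpha carbon, must beat O-closure of the enol oxygen onto an ester to a pyranone. Both phenols of A7 are free, so the 2-OMe/4-OH pattern depends on a kinetically selective mono-allylation at a C4 hydroxyl that is flanked by two prenyl groups.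
- Comparison: the chosen plan differentiates the oxygens structurally, since one of them is inside the acetal, and the ring geometry excludes the competing closures. A7 is nevertheless retained as the intermediate of the fallback for the key step.

Key step: step 7

## Route

Remark: 5-methylhex-4-enoic acid (7) is treated as a purchasable building block.

Remark: 9, 10 and 11 are formed without stereocontrol at C3 and C5 (and at C1 and C6 in 11) and are used as mixtures, since every stereocentre is lost on aromatisation.

Step 1
Reactants: 1 3-(4-hydroxyphenyl)propanoic acid (phloretic acid)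
Product: 2 allyl 3-[4-(allyloxy)phenyl]propanoate
Conditions: allyl bromide, K2CO3, DMF, 50 °C
Reagents that add atoms: allyl bromide, C=CCBr
Why: Williamson etherification of the phenoxide and SN2 O-alkylation of the carboxylate take place together under carbonate base; the allyl ether matches the final global deprotection and the ester is the acyl donor for step 2.

Step 2
Reactants: 2 allyl 3-[4-(allyloxy)phenyl]propanoate
Product: 3 3-[4-(allyloxy)phenyl]-N-methoxy-N-methylpropanamide
Conditions: MeNHOMe·HCl, iPrMgCl, THF, −20 to 0 °C
Reagents that add atoms: N,O-dimethylhydroxylamine hydrochloride, Cl.CNOC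
Why: Direct aminolysis of an unhindered ester by the chloromagnesium amide of N,O-dimethylhydroxylamine (Weinreb amide formation from esters); the aryl allyl ether is inert to the Grignard base at this temperature.

Step 3
Reactants: 4 2,2,6-trimethyl-4H-1,3-dioxin-4-one; 5 1-bromo-3-methylbut-2-ene (prenyl bromide)
Product: 6 2,2-dimethyl-6-(4-methylpent-3-en-1-yl)-4H-1,3-dioxin-4-one
Conditions: LiN(iPr)2, THF/DMPU, −78 °C; then 5, −78 to −40 °C
Reagents that add atoms: none
Why: Vinylogous enolate alkylation: the lithium dienolate of the dioxinone reacts with reactive allylic halides at the exocyclic gamma carbon in the presence of a dipolar cosolvent, and SN2 attack at the primary carbon of 5 keeps the prenyl unit linear.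

Step 4
Reactants: 7 5-methylhex-4-enoic acid
Product: 8 5-methylhex-4-enoyl chloride
Conditions: (COCl)2, cat. DMF, CH2Cl2, 0 °C to rt; volatiles removed, used crude
Reagents that add atoms: oxalyl chloride, O=C(Cl)C(=O)Cl
Why: Standard Vilsmeier-catalysed conversion of a carboxylic acid to its chloride; low temperature and immediate evaporation keep hydrogen chloride from adding to the trisubstituted olefin.

Step 5
Reactants: 6 2,2-dimethyl-6-(4-methylpent-3-en-1-yl)-4H-1,3-dioxin-4-one; 8 5-methylhex-4-enoyl chloride
Product: 9 6-(2,10-dimethyl-6-oxoundeca-2,9-dien-5-yl)-2,2-dimethyl-4H-1,3-dioxin-4-one (racemic)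
Conditions: 6 (2 equiv), LiN(SiMe3)2, THF, −78 °C; then 8 (1 equiv), −78 °C; aq. NH4Cl
Reagents that add atoms: none
Why: Claisen-type C-acylation of a dioxinone lithium dienolate at its gamma carbon by an acid chloride, the standard entry to keto-dioxinones; the second equivalent of dienolate takes up the acidic C3 proton of the product and is recovered as 6, and the new C3 stereocentre is formed racemic and erased later.

Step 6
Reactants: 9 6-(2,10-dimethyl-6-oxoundeca-2,9-dien-5-yl)-2,2-dimethyl-4H-1,3-dioxin-4-one; 3 3-[4-(allyloxy)phenyl]-N-methoxy-N-methylpropanamide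
Product: 10 6-{1-[4-(allyloxy)phenyl]-9-methyl-4-(3-methylbut-2-en-1-yl)-3,5-dioxodec-8-en-6-yl}-2,2-dimethyl-4H-1,3-dioxin-4-one (mixture of diastereomers and keto–enol tautomers)
Conditions: LiN(iPr)2 (2.2 equiv), THF, −78 °C; then 3, −78 to −20 °C; aq. NH4Cl; used crude
Reagents that add atoms: none
Why: Regioselective Claisen condensation of a keto-dioxinone dianion at its terminal, more basic carbon (C5) with a Weinreb amide; the chelated tetrahedral adduct prevents over-addition and releases the 1,3-diketone only on quench, and the uncontrolled centres at C3 and C5 are of no consequence.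

Step 7
Reactants: 10 6-{1-[4-(allyloxy)phenyl]-9-methyl-4-(3-methylbut-2-en-1-yl)-3,5-dioxodec-8-en-6-yl}-2,2-dimethyl-4H-1,3-dioxin-4-one
Product: 12 5-{2-[4-(allyloxy)phenyl]ethyl}-7-hydroxy-2,2-dimethyl-6,8-bis(3-methylbut-2-en-1-yl)-4H-1,3-benzodioxin-4-one, via cyclic aldol adduct 11 (not isolated)
Conditions: Et3N, CH2Cl2, rt
Reagents that add atoms: none
Why: Triethylamine reversibly removes the C3 proton of 10 and gives the cross-conjugated dienolate in which the dioxinone alpha carbon C1 is nucleophilic. C1 adds to the C6 ketone in an intramolecular aldol reaction, a 6-(enolendo)-exo-trig closure that forms the C1–C6 bond and the carbocycle of adduct 11. E1cB loss of one molecule of water across C1–C6 and enolisation of the C4 ketone through C5–H then aromatise ring A, which makes the sequence irreversible. The closest known reaction type is the amine-induced aldol aromatisation of diketo-dioxinones to 7-hydroxybenzodioxinones, the laboratory counterpart of tetraketide cyclisation. No stereocentre remains in 12; those of 10 and 11 are destroyed. The step needs aldol closure to win over Claisen closure of C5 onto the carboxyl carbon and over lactonisation of the C4 enol oxygen to a pyranone; the dioxinone ring holds the carboxyl carbon trans to C3 across the C1=C2 bond, so neither of those six-membered closures can be reached and C1–C6 is the only six-membered carbon–carbon closure available. The more acidic C5 proton gives an enolate with no electrophile within reach, which is a resting state and not a diversion. The acetonide keeps the C2 oxygen masked, so C4–OH is the only free phenol of 12.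

Step 8
Reactants: 12 5-{2-[4-(allyloxy)phenyl]ethyl}-7-hydroxy-2,2-dimethyl-6,8-bis(3-methylbut-2-en-1-yl)-4H-1,3-benzodioxin-4-one
Product: 13 7-(allyloxy)-5-{2-[4-(allyloxy)phenyl]ethyl}-2,2-dimethyl-6,8-bis(3-methylbut-2-en-1-yl)-4H-1,3-benzodioxin-4-one
Conditions: allyl bromide, K2CO3, DMF, rt
Reagents that add atoms: allyl bromide, C=CCBr
Why: Williamson O-allylation of the single free phenol; both ortho positions are blocked, so C-allylation is excluded, and the dioxinone tolerates anhydrous carbonate.

Step 9
Reactants: 13 7-(allyloxy)-5-{2-[4-(allyloxy)phenyl]ethyl}-2,2-dimethyl-6,8-bis(3-methylbut-2-en-1-yl)-4H-1,3-benzodioxin-4-one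
Product: 14 allyl 4-(allyloxy)-6-{2-[4-(allyloxy)phenyl]ethyl}-2-hydroxy-3,5-bis(3-methylbut-2-en-1-yl)benzoate
Conditions: NaH, allyl alcohol, THF, 0 °C to rt; aq. NH4Cl
Reagents that add atoms: allyl alcohol, C=CCO
Why: Alkoxide opening (transesterification) of the benzodioxinone: the alkoxide adds to the lactone carbonyl, the hemiketal alkoxide leaves and sheds acetone, and the phenoxide of the allyl salicylate results with C2–OH as the only free hydroxyl. The allyl ester is chosen because this doubly ortho-substituted benzoate could not be saponified later.

Step 10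
Reactants: 14 allyl 4-(allyloxy)-6-{2-[4-(allyloxy)phenyl]ethyl}-2-hydroxy-3,5-bis(3-methylbut-2-en-1-yl)benzoate
Product: 15 allyl 4-(allyloxy)-6-{2-[4-(allyloxy)phenyl]ethyl}-2-methoxy-3,5-bis(3-methylbut-2-en-1-yl)benzoate
Conditions: MeI, Cs2CO3, DMF, rt
Reagents that add atoms: iodomethane, CI
Why: Williamson methylation of the only remaining phenol; the chelated, hindered salicylate hydroxyl is alkylated as its caesium phenoxide in a dipolar solvent, and no other nucleophilic site is present.

Step 11
Reactants: 15 allyl 4-(allyloxy)-6-{2-[4-(allyloxy)phenyl]ethyl}-2-methoxy-3,5-bis(3-methylbut-2-en-1-yl)benzoate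
Product: 16 4-hydroxy-6-[2-(4-hydroxyphenyl)ethyl]-2-methoxy-3,5-bis(3-methylbut-2-en-1-yl)benzoic acid
Conditions: Pd(PPh3)4 (cat.), morpholine, THF, rt; cold dilute aqueous citric acid work-up
Reagents that add atoms: none
Why: Tsuji–Trost deallylation: zerovalent palladium ionises the allyl ester and both aryl allyl ethers to π-allyl complexes that morpholine intercepts; the prenyl chains are not allylic electrophiles, and neither acid nor hydrogen is used.

## Compound list

1 | 3-(4-hydroxyphenyl)propanoic acid (phloretic acid) | OC(=O)CCc1ccc(O)cc1 | starting material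
2 | allyl 3-[4-(allyloxy)phenyl]propanoate | C=CCOC(=O)CCc1ccc(OCC=C)cc1 | intermediate
3 | 3-[4-(allyloxy)phenyl]-N-methoxy-N-methylpropanamide | CON(C)C(=O)CCc1ccc(OCC=C)cc1 | intermediate
4 | 2,2,6-trimethyl-4H-1,3-dioxin-4-one | CC1=CC(=O)OC(C)(C)O1 | starting material
5 | 1-bromo-3-methylbut-2-ene (prenyl bromide) | CC(C)=CCBr | starting material
6 | 2,2-dimethyl-6-(4-methylpent-3-en-1-yl)-4H-1,3-dioxin-4-one | CC1(C)OC(=O)C=C(O1)CCC=C(C)C | intermediate
7 | 5-methylhex-4-enoic acid | CC(C)=CCCC(=O)O | starting material
8 | 5-methylhex-4-enoyl chloride | CC(C)=CCCC(=O)Cl | intermediate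
9 | 6-(2,10-dimethyl-6-oxoundeca-2,9-dien-5-yl)-2,2-dimethyl-4H-1,3-dioxin-4-one (racemic) | CC1(C)OC(=O)C=C(O1)C(CC=C(C)C)C(=O)CCC=C(C)C | intermediate
10 | 6-{1-[4-(allyloxy)phenyl]-9-methyl-4-(3-methylbut-2-en-1-yl)-3,5-dioxodec-8-en-6-yl}-2,2-dimethyl-4H-1,3-dioxin-4-one (stereoisomer mixture) | CC1(C)OC(=O)C=C(O1)C(CC=C(C)C)C(=O)C(CC=C(C)C)C(=O)CCc1ccc(OCC=C)cc1 | intermediate
11 | 5-{2-[4-(allyloxy)phenyl]ethyl}-5-hydroxy-2,2-dimethyl-6,8-bis(3-methylbut-2-en-1-yl)-4a,5-dihydro-4H-1,3-benzodioxine-4,7(6H)-dione (stereoisomer mixture, not isolated) | CC1(C)OC(=O)C2C(O1)=C(CC=C(C)C)C(=O)C(CC=C(C)C)C2(O)CCc1ccc(OCC=C)cc1 | intermediate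
12 | 5-{2-[4-(allyloxy)phenyl]ethyl}-7-hydroxy-2,2-dimethyl-6,8-bis(3-methylbut-2-en-1-yl)-4H-1,3-benzodioxin-4-one | CC1(C)OC(=O)c2c(CCc3ccc(OCC=C)cc3)c(CC=C(C)C)c(O)c(CC=C(C)C)c2O1 | intermediate
13 | 7-(allyloxy)-5-{2-[4-(allyloxy)phenyl]ethyl}-2,2-dimethyl-6,8-bis(3-methylbut-2-en-1-yl)-4H-1,3-benzodioxin-4-one | CC1(C)OC(=O)c2c(CCc3ccc(OCC=C)cc3)c(CC=C(C)C)c(OCC=C)c(CC=C(C)C)c2O1 | intermediate
14 | allyl 4-(allyloxy)-6-{2-[4-(allyloxy)phenyl]ethyl}-2-hydroxy-3,5-bis(3-methylbut-2-en-1-yl)benzoate | C=CCOC(=O)c1c(O)c(CC=C(C)C)c(OCC=C)c(CC=C(C)C)c1CCc1ccc(OCC=C)cc1 | intermediate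
15 | allyl 4-(allyloxy)-6-{2-[4-(allyloxy)phenyl]ethyl}-2-methoxy-3,5-bis(3-methylbut-2-en-1-yl)benzoate | C=CCOC(=O)c1c(OC)c(CC=C(C)C)c(OCC=C)c(CC=C(C)C)c1CCc1ccc(OCC=C)cc1 | intermediate
16 | 4-hydroxy-6-[2-(4-hydroxyphenyl)ethyl]-2-methoxy-3,5-bis(3-methylbut-2-en-1-yl)benzoic acid | COc1c(CC=C(C)C)c(O)c(CC=C(C)C)c(CCc2ccc(O)cc2)c1C(=O)O | target

## Step count and risk

Total step count: 11. Longest linear sequence: 8 steps (steps 3, 5, 6, 7, 8, 9, 10, 11 from dioxinone 4; the branches from 1 and from 7 are equally long).

**Step 7 (key step).** Both carbons flanking the C4 ketone carry a prenyl group, so deprotonation at the tertiary C3 position may be slow while the substrate rests as its C5 enolate. Cyclisation could then lag behind O-closure of the C6 enol onto C2, or dehydration of the aldol adduct could stall. The fallback sets out from 10 and returns at 14.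
- Heating 10 in toluene with allyl alcohol would open the dioxinone by retro-[4+2] loss of acetone to 9-[4-(allyloxy)phenyl]-4,6-bis(3-methylbut-2-en-1-yl)non-1-ene-1,3,5,7-tetraone F1.
- The alcohol traps this acylketene as allyl 9-[4-(allyloxy)phenyl]-4,6-bis(3-methylbut-2-en-1-yl)-3,5,7-trioxononanoate F2.
- In F2 the future C1 is a true beta-keto ester methylene that needs no deprotonation at a tertiary centre. It closes onto the C6 ketone with Cs2CO3 and, after mild acidification, gives allyl 2,4-dihydroxy-3,5-bis(3-methylbut-2-en-1-yl)-6-{2-[4-(allyloxy)phenyl]ethyl}benzoate F3, the same compound as A7.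
- Allylation of the non-chelated C4 hydroxyl (allyl bromide, K2CO3, acetone) then gives 14.

This gives up the built-in oxygen differentiation and recovers it by chelation-controlled selective alkylation.

**Step 6.** Double deprotonation of 9 may be incomplete at the tertiary C3–H. Proton transfer from C3–H to the C5 enolate would then quench the nucleophile, and a hindered secondary enolate may add sluggishly to an amide. The fallback sets out from 3 and 9 and returns at 10.
- Reduction of 3 with iBu2AlH at −78 °C would give 3-[4-(allyloxy)phenyl]propanal F4.
- Aldol addition of the dianion of 9 to this far more electrophilic partner would give 6-{1-[4-(allyloxy)phenyl]-3-hydroxy-9-methyl-4-(3-methylbut-2-en-1-yl)-5-oxodec-8-en-6-yl}-2,2-dimethyl-4H-1,3-dioxin-4-one F5.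
- Dess–Martin oxidation of the secondary alcohol then gives 10.

**Step 5.** The substituted dienolate may be acylated on oxygen or at the ring alpha carbon, or acylated twice. The fallback sets out from 4 and 8 and returns at 9.
- The unsubstituted lithium dienolate of 4 is acylated with 8 to give 2,2-dimethyl-6-(6-methyl-2-oxohept-5-en-1-yl)-4H-1,3-dioxin-4-one F6.
- Its doubly activated C3 methylene is then alkylated with 5 (K2CO3, acetone) to give 9.

The order of prenylation and acylation is reversed, so that the acylation uses a primary dienolate.

**Step 3.** Alkylation may occur at the alpha carbon or twice, and the dienolate may self-condense. The fallback sets out from 8 and returns at 6.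
- Acylation of Meldrum's acid with 8 (pyridine, CH2Cl2) gives 5-(1-hydroxy-5-methylhex-4-en-1-ylidene)-2,2-dimethyl-1,3-dioxane-4,6-dione F7.
- Heating F7 in toluene with acetone releases 7-methylocta-1,6-diene-1,3-dione F8.
- Acetone captures this acylketene in a [4+2] cycloaddition to give 6.

The dioxinone ring is thus built around the side chain, with no dienolate alkylation.

**Step 9.** Alkoxide attack on the lactone carbonyl may be slowed by the C6 chain. The phenoxide product may also be lost through retro-processes on prolonged exposure to base. The fallback sets out from 13 and returns at 14.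
- Hydrolysis with KOH in aqueous DMSO gives 4-(allyloxy)-6-{2-[4-(allyloxy)phenyl]ethyl}-2-hydroxy-3,5-bis(3-methylbut-2-en-1-yl)benzoic acid F9.
- Chemoselective O-alkylation of its carboxylate (allyl bromide, KHCO3, DMF) gives 14, the chelated C2 hydroxyl staying free.

## Further compounds

F1 | step 7 | 9-[4-(allyloxy)phenyl]-4,6-bis(3-methylbut-2-en-1-yl)non-1-ene-1,3,5,7-tetraone | O=C=CC(=O)C(CC=C(C)C)C(=O)C(CC=C(C)C)C(=O)CCc1ccc(OCC=C)cc1
F2 | step 7 | allyl 9-[4-(allyloxy)phenyl]-4,6-bis(3-methylbut-2-en-1-yl)-3,5,7-trioxononanoate | C=CCOC(=O)CC(=O)C(CC=C(C)C)C(=O)C(CC=C(C)C)C(=O)CCc1ccc(OCC=C)cc1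
F3 | step 7 | allyl 2,4-dihydroxy-3,5-bis(3-methylbut-2-en-1-yl)-6-{2-[4-(allyloxy)phenyl]ethyl}benzoate | C=CCOC(=O)c1c(O)c(CC=C(C)C)c(O)c(CC=C(C)C)c1CCc1ccc(OCC=C)cc1
F4 | step 6 | 3-[4-(allyloxy)phenyl]propanal | O=CCCc1ccc(OCC=C)cc1
F5 | step 6 | 6-{1-[4-(allyloxy)phenyl]-3-hydroxy-9-methyl-4-(3-methylbut-2-en-1-yl)-5-oxodec-8-en-6-yl}-2,2-dimethyl-4H-1,3-dioxin-4-one | CC1(C)OC(=O)C=C(O1)C(CC=C(C)C)C(=O)C(CC=C(C)C)C(O)CCc1ccc(OCC=C)cc1
F6 | step 5 | 2,2-dimethyl-6-(6-methyl-2-oxohept-5-en-1-yl)-4H-1,3-dioxin-4-one | CC1(C)OC(=O)C=C(O1)CC(=O)CCC=C(C)C
F7 | step 3 | 5-(1-hydroxy-5-methylhex-4-en-1-ylidene)-2,2-dimethyl-1,3-dioxane-4,6-dione | CC(C)=CCCC(O)=C1C(=O)OC(C)(C)OC1=O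
F8 | step 3 | 7-methylocta-1,6-diene-1,3-dione | O=C=CC(=O)CCC=C(C)C
F9 | step 9 | 4-(allyloxy)-6-{2-[4-(allyloxy)phenyl]ethyl}-2-hydroxy-3,5-bis(3-methylbut-2-en-1-yl)benzoic acid | OC(=O)c1c(O)c(CC=C(C)C)c(OCC=C)c(CC=C(C)C)c1CCc1ccc(OCC=C)cc1
A1 | alternative 1 | methyl 4-(ethoxycarbonyloxy)-2-methoxy-3,5-bis(3-methylbut-2-enyl)-6-[2-(4-triisopropylsilyloxyphenyl)ethyl]benzoate | COC(=O)c1c(OC)c(CC=C(C)C)c(OC(=O)OCC)c(CC=C(C)C)c1CCc1ccc(O[Si](C(C)C)(C(C)C)C(C)C)cc1
A2 | alternative 1 | methyl 3,5-bis(chloromethyl)-4-(ethoxycarbonyloxy)-2-methoxy-6-[2-(4-triisopropylsilyloxyphenyl)ethyl]benzoate | COC(=O)c1c(OC)c(CCl)c(OC(=O)OCC)c(CCl)c1CCc1ccc(O[Si](C(C)C)(C(C)C)C(C)C)cc1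
A3 | alternative 1 | 1-bromo-2-methylprop-1-ene | CC(C)=CBr
A4 | alternative 2 | 2,4-bis(3-methylbut-2-enyl)-3-triisopropylsilyloxy-5-[2-(4-triisopropylsilyloxyphenyl)ethyl]phenol | Oc1cc(CCc2ccc(O[Si](C(C)C)(C(C)C)C(C)C)cc2)c(CC=C(C)C)c(O[Si](C(C)C)(C(C)C)C(C)C)c1CC=C(C)C
A5 | alternative 2 | 2-(3-methylbut-2-enyl)-3-[2-(4-triisopropylsilyloxyphenyl)ethyl]cyclobut-2-en-1-one | O=C1CC(CCc2ccc(O[Si](C(C)C)(C(C)C)C(C)C)cc2)=C1CC=C(C)C
A6 | alternative 2 | triisopropyl[(5-methylhex-4-en-1-yn-1-yl)oxy]silane | CC(C)=CCC#CO[Si](C(C)C)(C(C)C)C(C)C
A7 | alternative 3 | allyl 2,4-dihydroxy-3,5-bis(3-methylbut-2-enyl)-6-[2-(4-allyloxyphenyl)ethyl]benzoate | C=CCOC(=O)c1c(O)c(CC=C(C)C)c(O)c(CC=C(C)C)c1CCc1ccc(OCC=C)cc1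
A8 | alternative 3 | 2,10-dimethylundeca-2,9-dien-6-one | CC(C)=CCCC(=O)CCC=C(C)C
A9 | alternative 3 | diallyl 2-{1-chloro-3-[4-(allyloxy)phenyl]propylidene}malonate | C=CCOC(=O)C(C(=O)OCC=C)=C(Cl)CCc1ccc(OCC=C)cc1
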